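Amounts first: the ochre run holds 150 mM of starting material against 180 mM of reagent, so starting material is its limiting reagent. The balance is short. When a share f of that charge has turned, the starting material left is the charge less f, and the reagent left is 1.20 charges less f. The green run has the same surplus of reagent, 30.0 mM, so it starts on the ochre line, 90.0 mM further along.

| setting | ochre | green | violet | red | teal |
|---|---|---|---|---|---|
| starting material | 150 mM | 60.0 mM | 150 mM | 300 mM | 150 mM |
| reagent | 180 mM | 90.0 mM | 90.0 mM | 180 mM | 180 mM |
| catalyst | 12.0 mM | 12.0 mM | 12.0 mM | 12.0 mM | 12.0 mM |
| time |  |  |  |  | 100 min |

| run | time / min | [target] / mM |
|---|---|---|
| ochre run | 8.4 | 10.6 |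
| ochre run | 17 | 24.5 |
| ochre run | 25 | 37.4 |
| ochre run | 34 | 49.1 |
| ochre run | 42 | 59.3 |
| green run | 8.4 | 2.5 |
| green run | 17 | 8.5 |
| green run | 25 | 11.2 |
| green run | 34 | 16.0 |
| green run | 42 | 20.0 |
| violet run | 8.4 | 6.9 |
| violet run | 17 | 17.5 |
| violet run | 25 | 29.0 |
| violet run | 34 | 38.2 |
| violet run | 42 | 47.4 |
| red run | 8.4 | 19.9 |
| red run | 17 | 48.8 |
| red run | 25 | 71.7 |
| red run | 34 | 95.0 |
| red run | 42 | 113.4 |

(standard deviation of a reading: 0.4 mM)

- Overall: starting material + reagent -> target, with catalyst as catalyst.
- Constant volume, constant temperature.
- Readings of a species count what is bound in complexes too.
- An order is taken over about fifteen percent of the charge, up and down.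

* the power of [reagent] that the first rate follows, about the charge of the ochre run; measure it at two percent of starting material made into target
* the power of [starting material] that the first rate follows, about the charge of the ochre run; measure it at two percent of starting material made into target (one fixed amount of target, the same in the runs compared)
* the green run starts with 90.0 mM less of starting material and of reagent than the ochre run, and with no target. Compared where both hold the same amount of starting material, once fifteen percent of what the green run was charged with has turned into target, is the green run faster, slower or alike (within a tenth)?
* target in the teal run at 100 min, as a share of the starting material charged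
* which of these the readings show (the substrate kills the catalyst / the substrate is lost by itself / the substrate ties up the catalyst / the catalyst wakes slowly)

In the ochre run the share turned went from 24.9% at 25 min to 39.5% at 42 min. That makes 0.0127 min⁻¹, which I call the turning constant: the share of the starting material still present that goes per minute, a pseudo-first-order constant. Over the same stretch the green run gave 0.0117 min⁻¹, the red run 0.0119 min⁻¹ and the violet run 0.00970 min⁻¹.

I turned the question round. For starting material to tie up the catalyst, the red run, holding 1.38 ochre charges of it at mid-stretch, had to turn a clearly smaller share per minute than the green run, holding 0.296. Instead the two readings stand level, though the red run also held more reagent at that stage. For a dying catalyst, the ochre constant had to fall with time, yet over the first interval it read 0.00872 min⁻¹, lower than later. So I committed to a catalyst that wakes slowly.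

The constant ranks instead with the reagent left at mid-stretch: 0.288 ochre charges in the violet run, 0.413 in green, 0.486 in red and 0.731 in ochre. At the compared point the green and ochre runs hold equal starting material and equal reagent, and the green run gets there between 17 min and 25 min, past the first interval, so I said alike. The teal run repeats the ochre charge. Beyond 42 min its reagent falls from 0.671 charges, and the red mid-stretch value lies lower on that way down, so I continued with the red constant and reached 69.6%. The orders I left open.

The forecast gave 0.27 for reagent, 0.65 for starting material, alike, 69%, a little below my figure, and the catalyst wakes slowly, on the ground that “Rates rise over the first interval or two in every run, then settle”.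

The teal run gave 69.5%. About the ochre charge the orders came out at 0.40 in reagent and 0.71 in starting material, the green run against the ochre run came out alike, and the answer to what the readings show was: the catalyst wakes slowly.

    active catalyst + reagent ⇌ catalyst-reagent complex, settled at all times (52.50 L mol⁻¹)
    catalyst-reagent complex + starting material → target + active catalyst (1.218 L mol⁻¹ min⁻¹)
    catalyst + reagent → active catalyst + reagent (1.800 L mol⁻¹ min⁻¹)

The fits with starting material tying up the catalyst and with the catalyst dying by itself put the teal run at 65.5% and 65.5%. On the green run, the constant 0.0117 min⁻¹ carried on from 42 min puts half of the charge at 66.6 min, and that run reached it at 68.4 min.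

(The numbers in the tables were computed on assumed constants.)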